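The readings are calculated with made-up constants; noise was put on by code.

An easy step opens the reckoning: divide target by starting material at the last reading, 4.00 d, of each earlier run.

common to all: starting material 0.25 M
- Monday's: coupling partner 0.50 M; second substrate 0.125 M; third substrate 0.025 M; run made earlier
- Tuesday's: coupling partner 0.50 M; second substrate 0.125 M; third substrate 0.10 M; run made earlier
- Thursday's: coupling partner 0.50 M; second substrate 0.19 M; third substrate 0.050 M; run made earlier
- flask: coupling partner 0.500 M; second substrate 0.125 M; third substrate 0.0500 M; time 6.0 d

| run | time / d | target / % | starting material / % |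
|---|---|---|---|
| Monday's | 0.104 | 14.7 | 74.6 |
| Monday's | 0.333 | 23.2 | 48.9 |
| Monday's | 1.04 | 21.3 | 39.9 |
| Monday's | 4.00 | 16.1 | 32.7 |
| Tuesday's | 0.104 | 11.9 | 74.5 |
| Tuesday's | 0.333 | 20.8 | 52.7 |
| Tuesday's | 1.04 | 17.4 | 40.5 |
| Tuesday's | 4.00 | 14.4 | 36.8 |
| Thursday's | 0.104 | 11.4 | 75.6 |
| Thursday's | 0.333 | 20.9 | 51.8 |
| Thursday's | 1.04 | 15.2 | 39.2 |
| Thursday's | 4.00 | 12.5 | 34.9 |

(each reading ± 1 percentage point)

- the best time, 6.0 d at the latest, for target
- the amount of target, in percent of the starting material charged, at that time
- the first time at which target reaches 11%, in the same percent, in d



That ratio is 0.492 in Monday's run. The first setting is third substrate. Suppose that it takes up coupling partner one for one. Raising it from Monday's 0.025 M to Tuesday's 0.10 M should then lower the ratio, and Tuesday reads less, 0.391. The second setting is second substrate. Thursday's run changes two charges against Monday's, 0.19 M of second substrate with 0.050 M of third substrate. Under the same supposition both should lower the ratio, and Thursday reads 0.358.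

Both settings therefore point to one concentration. If target forms reversibly from starting material and coupling partner, the late ratio is first-order in c(coupling partner), taken as the charge minus both substrates and the target formed. Dividing each ratio by that amount gives 1.59 /M, 1.64 /M and 1.57 /M. Their mean, read with the scatter of the readings, is the late quotient (an equilibrium constant), target over starting material and c(coupling partner), 1.60 /M.

The last setting is time. Waiting past the peak should cost target while coupling partner is being used, and Monday's target falls from 23.2% at 0.333 d to 16.1% at 4.00 d. For this flask, taking the target formed as the mean of Monday's and Tuesday's last readings, my reckoning gives a late ratio of 0.458. The quotient gives no peak, so the peak is read from Monday's and Tuesday's runs: near 0.333 d, between 20.8% and 23.2%, with the asked level passed before 0.104 d.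

The forecast puts the peak at 0.42 d with 22.5% of target and the asked level at 0.083 d: “More third substrate lowers the target slightly”.

The flask peaks at 0.422 d with 22.7% of target and reaches the asked level at 0.0713 d.

    second substrate + coupling partner → second product (k = 1.68 × 10⁻⁴ /M/s)
    target → over-reaction product (k = 5.38 × 10⁻⁸ /s)
    third substrate + coupling partner → third product (k = 8.74 × 10⁻⁵ /M/s)
    starting material ⇌ dormant form (K = 1.44, k = 1.57 × 10⁻⁵ /s)
    starting material + coupling partner ⇌ target (K = 1.60 /M, k = 4.84 × 10⁻⁵ /M/s)

At 6.0 d, the step between starting material with coupling partner and target, taken by itself, relaxes with a half-life of 0.166 d, far shorter than the time allowed. The flask's ratio then stands at 0.455. In the neighbour charged with 1.2 M of coupling partner, 77.4% of that charge is left at 6.00 d, so the late quotient gives a ratio of 1.49, and that neighbour stands at 1.48.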